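If the next run is to hand on bis adduct rather than its over-reaction product, the choice lies between repeating one of these flasks as it stands and changing its charge, bath or clock.

| flask | substrate | coupling partner | temperature | time |
|---|---|---|---|---|
| south | 0.0020 M | 2.00 equiv | 0 °C | 2.0 s |
| south-east | 0.0020 M | 2.00 equiv | 20 °C | 2.0 s |
| east | 0.0020 M | 2.00 equiv | 60 °C | 2.0 s |
| north-east | 0.0020 M | 2.00 equiv | 40 °C | 2.0 s |

- the flask with the highest share of bis adduct in all that became bis adduct or tris adduct or tetra adduct or over-reaction product ("all alike" if they lie within 1.5 percentage points) (south / south-east / east / north-east / all alike)
- share of bis adduct in all that became bis adduct or tris adduct or tetra adduct or over-reaction product, south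
- share of bis adduct in all that became bis adduct or tris adduct or tetra adduct or over-reaction product, south-east
- share of bis adduct in all that became bis adduct or tris adduct or tetra adduct or over-reaction product, east
- share of bis adduct in all that became bis adduct or tris adduct or tetra adduct or over-reaction product, north-east

    bis adduct → over-reaction product (k1 = 0.29 s⁻¹, Ea1 = 69.0 kJ mol⁻¹)
    substrate + coupling partner → single product (k2 = 160 L mol⁻¹ s⁻¹, Ea2 = 45.0 kJ mol⁻¹)
    coupling partner + single product → bis adduct (k3 = 140 L mol⁻¹ s⁻¹, Ea3 = 39.0 kJ mol⁻¹)
    coupling partner + tris adduct → tetra adduct (k4 = 98 L mol⁻¹ s⁻¹, Ea4 = 45.0 kJ mol⁻¹)
    coupling partner + bis adduct → tris adduct (k5 = 12 L mol⁻¹ s⁻¹, Ea5 = 36.0 kJ mol⁻¹)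
    (constants at 0 °C)

- at 0 °C the constants are as listed, elsewhere as the activation energies make them

Substrate is charged in the smaller amount, but the coupling partner at 2.00 equiv is just the two that each bis adduct takes, so neither stands in excess for bis adduct, and what has left substrate is found in single product, bis adduct, tris adduct, tetra adduct and over-reaction product. The asked share reads the last four of these. In south, coupling of bis adduct towards tris adduct starts with a pseudo-first-order constant of 0.0480 s⁻¹, slower than the loss of bis adduct to over-reaction product at 0.29 s⁻¹, so the share is chiefly a contest between bis adduct and over-reaction product. That contest is told by the drain number, the first-order constant of that loss times the time allowed, 0.580 in south. My own reckoning takes a steady feed of bis adduct, for which the share is one minus the exponential of minus the drain number, divided by the drain number. South suits this, as substrate there has a coupling time of 1.56 s, close to the 2.0 s allowed, and the share comes to 75.9 %. Warming raises the drain number to 4.61 in south-east, 28.1 in north-east and 138 in east, giving shares of 21.5 %, 3.56 % and 0.725 %. These warm figures are likely high, since the coupling time in east, 0.0441 s, is far shorter than the run, which makes a steady feed a poor assumption for east. The decision is therefore to repeat south, whose drain number is the smallest, leaving the coupling partner at 2.00 equiv, the two that each bis adduct takes, and keeping the clock at 2.0 s.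

The forecast names south, with 76 % in south, 14.5 % in south-east, 0.7 % in north-east and 0.05 % in east, holding that bis adduct “otherwise sits at a small steady level”, and its warm figures lie below this reckoning. The simulation puts south highest, with 76.5 % in south, 14.1 % in south-east, 0.705 % in north-east and 0.0573 % in east.

South, at a drain number of 0.580, reads 76.5 % against the reckoned 75.9 %, while south-east falls below its reckoned share. The time allowed is the main reason south keeps its bis adduct: left for 20.0 s, south has a drain number of 5.80 and a steady-feed share of 17.2 %, yet it reads 4.75 %, down from 76.5 %. That reading lies below the steady-feed figure, with substrate in south down to 3.65 % of its charge and over-reaction product holding 74.0 %.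

Its constants come from no measurement; the result is computed.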